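**Retrosynthetic overview**
- Lehualide A ⇒ C1′–C2′ bond: Ni(0)-catalysed coupling of an (E)-alkenylalane (Zr-catalysed methylalumination of a C18 terminal alkyne, sets 2′E) with a 6-chloromethyl-4-OMOM-2-pyranone, then MOM removal.
- C18 alkyne ⇒ Ph–C11′ and C7′–C8′ bonds in one step: a proposed Pd-catalysed three-component aryl–alkenylation of isoprene with iodobenzene and a (Z)-alkenylboronate (sets 9′E).
- (Z)-Alkenylboronate ⇒ (Z)-3-iodobut-2-en-1-ol (Red-Al/I2 on but-2-yn-1-ol, sets 6′Z) and lithiated 1-(trimethylsilyl)propyne.
- Chloromethylpyranone ⇒ 4-hydroxy-3-methoxy-5,6-dimethyl-2-pyranone ⇒ 3,5-diketo ester from methyl methoxyacetate, propionyl chloride and an acetyl Weinreb amide.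
- Rings: the 2-pyranone is the only ring constructed (step 3); the benzene ring is bought as iodobenzene.

Assumption: lehualide A has no stereogenic centre, so "single enantiomer" is read as the single (2′E,6′Z,9′E) geometric isomer in the SMILES.

**Pyranone fragment**

Step 1
Reactants: 1 methyl methoxyacetate; 2 propionyl chloride
Product: 3 methyl 2-methoxy-3-oxopentanoate (racemic)
Conditions: 1 (2.0 equiv), LDA (2.0 equiv), THF, −78 °C; then 2 (1.0 equiv), −78 → 0 °C; aq NH4Cl
Reagents that add atoms: none (all atoms from 1 and 2)
Why: Crossed Claisen condensation: the lithium enolate of the α-alkoxy ester is C-acylated by the acid chloride, and the second equivalent of enolate deprotonates the more acidic β-keto ester product so it is not acylated again.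

Step 2
Reactants: 3 methyl 2-methoxy-3-oxopentanoate; 4 N-methoxy-N-methylacetamide
Product: 5 methyl 2-methoxy-4-methyl-3,5-dioxohexanoate (diastereomer/enol mixture)
Conditions: LDA (2.2 equiv), THF, −78 → 0 °C; then 4 (1.1 equiv), −78 → 0 °C; aq HCl work-up
Reagents that add atoms: none (all atoms from 3 and 4)
Why: β-Keto ester dianion γ-acylation (Weiler/Harris type): the more reactive C4 carbanion adds to the Weinreb amide, whose chelated tetrahedral intermediate prevents over-addition; the C2 and C4 stereocentres are irrelevant because both become sp2 in step 3.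

Step 3
Reactants: 5 methyl 2-methoxy-4-methyl-3,5-dioxohexanoate
Product: 6 4-hydroxy-3-methoxy-5,6-dimethyl-2H-pyran-2-one
Conditions: DBU (1.5 equiv), toluene, 60 °C; then dilute HCl
Reagents that add atoms: none
Why: Base-mediated enol-lactonisation of a 3,5-diketo ester: the C5 enolate oxygen attacks the methyl ester to close the six-membered lactone with loss of MeOH, driven by formation of the conjugated 4-hydroxy-2-pyranone.

Step 4
Reactants: 6 4-hydroxy-3-methoxy-5,6-dimethyl-2H-pyran-2-one
Product: 7 3-methoxy-4-(methoxymethoxy)-5,6-dimethyl-2H-pyran-2-one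
Conditions: MOMCl (1.3 equiv), i-Pr2NEt, CH2Cl2, 0 °C → rt
Reagents that add atoms: chloromethyl methyl ether, COCCl
Why: O-Alkylation of the acidic vinylogous-acid hydroxyl (Williamson-type acetal formation), assumed to occur mainly at O-4 (C3 and C5 are blocked, so no C-alkylation); it masks the proton that would quench the alane in step 12.

Step 5
Reactants: 7 3-methoxy-4-(methoxymethoxy)-5,6-dimethyl-2H-pyran-2-one
Product: 8 6-(chloromethyl)-3-methoxy-4-(methoxymethoxy)-5-methyl-2H-pyran-2-one
Conditions: LDA (1.1 equiv), THF, −78 °C, 30 min; cannulate into C2Cl6 (1.5 equiv), THF, −78 °C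
Reagents that add atoms: hexachloroethane, ClC(Cl)(Cl)C(Cl)(Cl)Cl
Why: Lateral (vinylogous) deprotonation: only the 6-methyl gives an anion delocalised through the ring onto the lactone carbonyl (the 5-methyl anion is merely allylic), and electrophilic chlorination by inverse addition limits dichlorination and self-alkylation.

**Side-chain fragment**

Step 6
Reactants: 9 but-2-yn-1-ol
Product: 10 (Z)-3-iodobut-2-en-1-ol
Conditions: Red-Al (1.6 equiv), THF, 0 °C → rt; EtOAc; then I2 (1.5 equiv), −78 → 0 °C
Reagents that add atoms: iodine, II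
Why: Hydroxyl-directed trans-hydroalumination of a propargylic alcohol gives the cyclic alkenylaluminate with Al on C3 cis to the CH2O group, and iodinolysis with retention gives the Z-iodide; this sets the 6′Z geometry of the target.

Step 7
Reactants: 10 (Z)-3-iodobut-2-en-1-ol
Product: 11 (Z)-1-bromo-3-iodobut-2-ene
Conditions: PBr3 (0.4 equiv), Et2O, 0 °C
Reagents that add atoms: phosphorus tribromide, BrP(Br)Br
Why: SN2 bromination of a primary allylic alcohol; the vinyl iodide and its geometry are untouched.

Step 8
Reactants: 11 (Z)-1-bromo-3-iodobut-2-ene; 12 1-(trimethylsilyl)propyne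
Product: 13 [(5Z)-6-iodohept-5-en-1-yn-1-yl]trimethylsilane
Conditions: 12 (1.2 equiv), n-BuLi, THF, −78 → −20 °C; then 11, −78 → −40 °C
Reagents that add atoms: none (all atoms from 11 and 12)
Why: Corey–Kirst-type propargylation: the stabilised lithio-silylpropyne alkylates the unhindered primary allylic bromide by SN2 at its propargylic carbon, too fast and too weakly basic to exchange or eliminate the vinyl iodide, whose Z geometry is unaffected.

Step 9
Reactants: 13 [(5Z)-6-iodohept-5-en-1-yn-1-yl]trimethylsilane
Product: 14 trimethyl[(5E)-6-(4,4,5,5-tetramethyl-1,3,2-dioxaborolan-2-yl)hept-5-en-1-yn-1-yl]silane (boron cis to the CH2CH2 chain, same geometry as 13; the descriptor is E only because B ranks below CH3)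
Conditions: t-BuLi (2.05 equiv), Et2O, −78 °C, 15 min; i-PrOBpin (1.5 equiv), −78 °C → rt; aq NH4Cl
Reagents that add atoms: 2-isopropoxy-4,4,5,5-tetramethyl-1,3,2-dioxaborolane, CC(C)OB1OC(C)(C)C(C)(C)O1
Why: Iodine–lithium exchange and borate trapping both proceed with retention at the alkenyl carbon, and keeping the alkenyllithium at −78 °C avoids 5-exo-dig carbolithiation onto the silylalkyne.

Step 10
Reactants: 14 alkenyl pinacolboronate; 15 iodobenzene; 16 isoprene
Product: 17 trimethyl[(5Z,8E)-6,8-dimethyl-10-phenyldeca-5,8-dien-1-yn-1-yl]silane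
Conditions: 15 (1.5 equiv), 16 (8 equiv), Pd2(dba)3 (3 mol%), 2-(5-CF3-pyridin-2-yl)-4,4-dimethyl-2-oxazoline (8 mol%), K3PO4 (2.5 equiv), H2O (5 equiv), DMA, 45 °C, sealed tube; 14 (1.0 equiv) added over 4 h
Reagents that add atoms: none (all atoms from 14, 15 and 16)
Why: Proposed new method: three-component aryl–alkenylation of isoprene. PhPdI from 15 carbopalladates the less hindered monosubstituted C3=C4 bond of s-trans isoprene with Ph going to C4, giving the syn-1-benzyl-2-methyl-π-allylpalladium. Slow addition of the hindered boronate and excess diene keep this insertion ahead of direct Suzuki coupling. Transmetallation and reductive elimination at the unsubstituted CH2 terminus then give the 1,4-adduct, with the new trisubstituted alkene E (benzyl syn to the 2-methyl) and the boronate geometry retained (6′Z). The closest known reaction type is the Pd-catalysed 1,4-difunctionalisation of 1,3-dienes with alkenyl triflates and boronic acids (Heck insertion/π-allyl Suzuki cascade); as far as I know it has not been shown with an aryl iodide electrophile and a stereodefined α-methyl (Z)-alkenylboronate nucleophile on isoprene.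

Step 11
Reactants: 17 silylated dienyne
Product: 18 (5Z,8E)-6,8-dimethyl-10-phenyldeca-5,8-dien-1-yne
Conditions: K2CO3 (0.5 equiv), MeOH, rt
Reagents that add atoms: none
Why: Methanolysis of the alkynyl C–Si bond (protiodesilylation) is selective and leaves the skipped diene and both alkene geometries untouched.

**Fragment union**

Step 12
Reactants: 18 (5Z,8E)-6,8-dimethyl-10-phenyldeca-5,8-dien-1-yne; 8 6-(chloromethyl)-3-methoxy-4-(methoxymethoxy)-5-methyl-2H-pyran-2-one
Product: 19 3-methoxy-4-(methoxymethoxy)-5-methyl-6-[(2E,6Z,9E)-3,7,9-trimethyl-11-phenylundeca-2,6,9-trien-1-yl]-2H-pyran-2-one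
Conditions: 18 (1.2 equiv), Me3Al (2.4 equiv), Cp2ZrCl2 (0.25 equiv), CH2Cl2, 0 °C → rt; evaporate volatiles; then 8 (1.0 equiv), NiCl2(PPh3)2 (5 mol%)/n-BuLi (10 mol%), THF, 0 °C → rt
Reagents that add atoms: trimethylaluminium, C[Al](C)C
Why: Negishi Zr-catalysed carboalumination adds Me and Al syn across the terminal alkyne with Me on the internal carbon, and Ni(0)-catalysed alkenylalane–heterobenzylic chloride cross-coupling proceeds with retention, so the pyranone CH2 ends cis to the new methyl (2′E); the trisubstituted alkenes are inert to methylalumination.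

Step 13
Reactants: 19 MOM-protected lehualide A
Product: 20 lehualide A, 4-hydroxy-3-methoxy-5-methyl-6-[(2E,6Z,9E)-3,7,9-trimethyl-11-phenylundeca-2,6,9-trien-1-yl]-2H-pyran-2-one
Conditions: PPTS (0.3 equiv), MeOH, 45 °C
Reagents that add atoms: none
Why: Acid-catalysed MOM acetal cleavage is easy here because the leaving group is the pyranonolate of a vinylogous acid, so conditions mild enough to leave the three trisubstituted alkenes and the skipped diene unchanged are sufficient.

**Compound list**
1 | methyl methoxyacetate | COCC(=O)OC | starting material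
2 | propionyl chloride | CCC(=O)Cl | starting material
3 | methyl 2-methoxy-3-oxopentanoate (racemic) | CCC(=O)C(OC)C(=O)OC | intermediate
4 | N-methoxy-N-methylacetamide | CC(=O)N(C)OC | starting material
5 | methyl 2-methoxy-4-methyl-3,5-dioxohexanoate (stereoisomer mixture) | COC(=O)C(OC)C(=O)C(C)C(C)=O | intermediate
6 | 4-hydroxy-3-methoxy-5,6-dimethyl-2H-pyran-2-one | COc1c(O)c(C)c(C)oc1=O | intermediate
7 | 3-methoxy-4-(methoxymethoxy)-5,6-dimethyl-2H-pyran-2-one | COCOc1c(C)c(C)oc(=O)c1OC | intermediate
8 | 6-(chloromethyl)-3-methoxy-4-(methoxymethoxy)-5-methyl-2H-pyran-2-one | COCOc1c(C)c(CCl)oc(=O)c1OC | intermediate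
9 | but-2-yn-1-ol | CC#CCO | starting material
10 | (Z)-3-iodobut-2-en-1-ol | C/C(I)=C/CO | intermediate
11 | (Z)-1-bromo-3-iodobut-2-ene | C/C(I)=C/CBr | intermediate
12 | 1-(trimethylsilyl)propyne | CC#C[Si](C)(C)C | starting material
13 | [(5Z)-6-iodohept-5-en-1-yn-1-yl]trimethylsilane | C/C(I)=C/CCC#C[Si](C)(C)C | intermediate
14 | trimethyl[(5E)-6-(4,4,5,5-tetramethyl-1,3,2-dioxaborolan-2-yl)hept-5-en-1-yn-1-yl]silane (B cis to the chain) | C/C(B1OC(C)(C)C(C)(C)O1)=C/CCC#C[Si](C)(C)C | intermediate
15 | iodobenzene | Ic1ccccc1 | starting material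
16 | isoprene (2-methylbuta-1,3-diene) | C=CC(C)=C | starting material
17 | trimethyl[(5Z,8E)-6,8-dimethyl-10-phenyldeca-5,8-dien-1-yn-1-yl]silane | C[Si](C)(C)C#CCC/C=C(/C)C/C(C)=C/Cc1ccccc1 | intermediate
18 | (5Z,8E)-6,8-dimethyl-10-phenyldeca-5,8-dien-1-yne | C#CCC/C=C(/C)C/C(C)=C/Cc1ccccc1 | intermediate
19 | 3-methoxy-4-(methoxymethoxy)-5-methyl-6-[(2E,6Z,9E)-3,7,9-trimethyl-11-phenylundeca-2,6,9-trien-1-yl]-2H-pyran-2-one | COCOc1c(OC)c(=O)oc(C/C=C(\C)CC/C=C(/C)C/C(C)=C/Cc2ccccc2)c1C | intermediate
20 | lehualide A | COc1c(O)c(C)c(C/C=C(\C)CC/C=C(/C)C/C(C)=C/Cc2ccccc2)oc1=O | target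

**Totals**
Total steps: 13. Longest linear sequence: 8 (steps 6–13); the pyranone branch is 5 steps (1–5) and joins at step 12.

**Three steps most likely to fail**
1. Step 10 (proposed three-component coupling). Risks: direct Ph–alkenyl Suzuki coupling, insertion at the wrong isoprene terminus, 1,2-addition, E/Z erosion by syn/anti π-allyl equilibration, partial loss of TMS. Fallback (known chemistry): prepare (E)-2-methyl-4-phenylbut-2-en-1-yl bromide from propargyl alcohol (Zr-catalysed carboalumination/I2, Pd-catalysed Negishi coupling with benzylzinc bromide, then PBr3). Couple it with 14 (allyl–alkenyl Suzuki) or with the alkenylzinc from 13 (Negishi) under Pd(0).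
2. Step 5 (lateral chlorination). Risks: dichlorination, self-alkylation of the anion by product 8. Fallback: avoid lateral metalation by carrying the oxygenated carbon from the start. Acylate the dianion of 3 with TBSOCH2C(O)N(OMe)Me (from methyl glycolate), cyclise to the 6-(silyloxymethyl)pyranone, then MOM protection, TBAF and MsCl/LiCl to reach 8.
3. Step 12 (carboalumination/Ni coupling). Risks: residual Me3Al attacking the pyranone or MOM group, reduction or homocoupling of 8. Fallback: reverse the polarity. Convert 18 into the (E)-alkenyl iodide (Zr-catalysed carboalumination, then I2), convert 8 into the pyranonylmethylzinc chloride (Zn dust, LiCl), and join them by Pd-catalysed Negishi coupling.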